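The earlier runs and the new flask were computed with made-up constants; noise was put on by code.

Friday's run still holds 84.2 % of its substrate at 60.0 min, yet its target reads 9.2 % there, below the 10.0 % of 30.0 min. Something other than substrate stops the rise, so I count the rise in lifetimes.

| flask | substrate | reagent in the second phase | remark | time | volume of the second phase over the first |
|---|---|---|---|---|---|
| Friday's | 10 mM | 16.5 mM | run made earlier |  |  |
| Tuesday's | 22 mM | 16.5 mM | run made earlier |  |  |
| Saturday's | 15 mM | 8.2 mM | run made earlier |  |  |
| flask | 15 mM | 16.5 mM |  | 50 min | 2.0 |

| run | time / min | target / % | substrate / % |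
|---|---|---|---|
| Friday's | 5.00 | 3.8 | 97.5 |
| Friday's | 15.0 | 7.4 | 91.2 |
| Friday's | 30.0 | 10.0 | 87.4 |
| Friday's | 40.0 | 9.7 | 86.4 |
| Friday's | 60.0 | 9.2 | 84.2 |
| Tuesday's | 5.00 | 3.6 | 97.4 |
| Tuesday's | 15.0 | 7.3 | 91.8 |
| Tuesday's | 30.0 | 9.0 | 88.1 |
| Tuesday's | 40.0 | 8.2 | 87.5 |
| Tuesday's | 60.0 | 8.9 | 85.3 |
| Saturday's | 5.00 | 2.1 | 99.0 |
| Saturday's | 15.0 | 4.5 | 95.0 |
| Saturday's | 30.0 | 4.2 | 94.4 |
| Saturday's | 40.0 | 5.2 | 93.6 |
| Saturday's | 60.0 | 5.4 | 92.1 |

(each reading ± 0.5 percentage points)

- in the second phase: reagent in the second phase; everything else is in the first
- charges count per volume of the first phase; a concentration in a rate is the amount of a species over the volume of its own phase; every rate counts per litre of the first phase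
- what was read earlier has a scatter of 0.5 percentage points, one standard deviation
- the earlier runs hold the two phases in the same ratio of volumes as the flask asked about

* the target standing at 50 min, as a percentage of the substrate charged
* the change that raises the amount of target at 50 min, in percent of the substrate charged most ("none" if none brings more than 2 percentage points) (ash / alder / none)
* amount of target at 50 min, in percent of the substrate charged, after ash

- ash: doubling the amount of reagent in the second phase, all else as stated
- alder: doubling the transfer coefficient of the reagent in the second phase, all else as stated

Friday's and Tuesday's runs differ in [substrate] and read alike in percent, so I pool them for the flask, whose [substrate] of 15 mM lies between theirs. Their late readings give a height of 9.17 %, and their first readings average 3.70 % at 5.00 min. Height over starting slope gives 12.4 min; this is the filling time, the relaxation time of a rise to a plateau.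

Two extremes can be done in the head. If target kept its starting slope, the flask would read 37.0 % at 50 min; if it stood at its height from the first moment, 9.17 %. A rise to a plateau stays under both, so I put the real flask just under the second, because 50 min is 4.04 filling times. The unfilled part is 1.76 % of the height, so I say 9.00 %.

Saturday's run, with half the reagent in the second phase, reads a height of 4.93 % and a filling time of 11.7 min. Scaling the height by the ratio of the two heights, I put ash at 17.1 %. I take alder to bring the filling forward, and the unfilled 0.16 percentage points is less than the 2 points mark, so I choose ash.

The forecast says 9.2 %, ash and 14 %: “Faster transfer mainly brings delivery forward, and the plateau is already reached, so ash is best.” My figures differ from its 9.2 % and 14 %, but the choice is the same.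

The flask gives 9.03 %; ash adds 7 points and reaches 16.1 %, while alder adds 0.056 points.

    target ⇌ isomer of the product (K = 1.80, k = 0.0177 min⁻¹)
    substrate + reagent in the reaction phase ⇌ target (K = 37.0 M⁻¹, k = 6.05 M⁻¹ min⁻¹)
    reagent in the reaction phase ⇌ reagent in the second phase, rate k3*([reagent in the reaction phase] - [reagent in the second phase]/K3) per volume of the first phase (partition coefficient = 1.81, kL = 0.159 min⁻¹)

In this flask, half of the turnover from substrate to target is done by 12.3 min, and half of that from target to isomer of the product by 27.9 min. At 50.0 min, 4.04 filling times of 12.4 min in, target is made at 0.923 of the rate at which it is used up, each step taken net. The neighbour flask, read at 30 min, is 2.42 filling times in; the count gives 8.35 %, and it holds 8.99 %.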